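**Retrosynthetic overview**
- The strategy rests on ring A: the pyran oxygen O1 sits on C8a para to the C6 ketone carbonyl, and the phenol oxygen sits on C7 ortho to it. Both aryl C–O bonds can therefore be made by fluoride displacement from a 2,4-difluoroaryl ketone.
- Late disconnections: the aryl methoxymethyl ether on ring B; C7–OH back to C7–F (SNAr with a hydroxide surrogate); O1–C8a back to a tertiary (Z)-allylic alcohol and the C8a fluoride (intramolecular SNAr).
- The Z-alkenol comes from Sonogashira coupling and semi-hydrogenation. The ketone comes from a fluorine-directed lithiation and Weinreb acylation. The prenyl group is placed between the two fluorines by the first lithiation of 1-bromo-2,4-difluorobenzene.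
- Ring order: rings A and B are bought; the pyran is the only ring formed, in step 7.

Key step: step 7

Remark: the target has no stereocentre; the only stereochemical element of the route is the Z alkene of the key-step precursor, which becomes the endocyclic C3=C4 bond.

**Route**

Step 1
Reactants: 1 3-(4-hydroxyphenyl)propanoic acid
Product: 3 3-(4-hydroxyphenyl)-N-methoxy-N-methylpropanamide, via acyl imidazolide 2 (not isolated)
Conditions: 1,1'-carbonyldiimidazole (1.1 equiv), THF, rt; then MeNHOMe·HCl, rt
Reagents that add atoms: N,O-dimethylhydroxylamine hydrochloride, CNOC.Cl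
Why: Amide coupling through the acyl imidazolide, which forms faster at the carboxylic acid than at the phenol, so the Weinreb amide should be obtained without protecting the phenol first.

Step 2
Reactants: 3 3-(4-hydroxyphenyl)-N-methoxy-N-methylpropanamide
Product: 4 N-methoxy-3-[4-(methoxymethoxy)phenyl]-N-methylpropanamide
Conditions: MOMCl, iPr2NEt, CH2Cl2, 0 °C → rt
Reagents that add atoms: chloromethyl methyl ether, COCCl
Why: O-alkylation of the phenol gives a methoxymethyl ether that should withstand the organolithium, palladium and carbonate steps ahead and leaves under mild acid at the end.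

Step 3
Reactants: 5 1-bromo-2,4-difluorobenzene; 6 1-bromo-3-methylbut-2-ene
Product: 8 1-bromo-2,4-difluoro-3-(3-methylbut-2-enyl)benzene, via aryllithium 7 (not isolated)
Conditions: LiN(iPr)2, THF, −78 °C; CuBr·SMe2 (10 mol %), then 6, −78 → −20 °C
Reagents that add atoms: none
Why: Directed ortho-metalation removes the C–H flanked by both fluorines, by far the most acidic, without bromine–lithium exchange, and copper-catalysed allylic substitution at the primary carbon of the bromide should give the linear prenyl arene.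

Step 4
Reactants: 8 1-bromo-2,4-difluoro-3-(3-methylbut-2-enyl)benzene; 4 N-methoxy-3-[4-(methoxymethoxy)phenyl]-N-methylpropanamide
Product: 11 1-[5-bromo-2,4-difluoro-3-(3-methylbut-2-enyl)phenyl]-3-[4-(methoxymethoxy)phenyl]propan-1-one, via aryllithium 9 (not isolated), via lithium hemiaminal chelate 10 (not isolated)
Conditions: LiN(iPr)2, THF, −78 °C; then 4, −78 → −50 °C; aq NH4Cl
Reagents that add atoms: none
Why: A second fluorine-directed ortho-lithiation should take the C–H next to fluorine rather than the one next to bromine, and the Weinreb ketone synthesis stops at the chelated tetrahedral adduct, so the ketone is released only on work-up and never meets the base.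

Step 5
Reactants: 11 1-[5-bromo-2,4-difluoro-3-(3-methylbut-2-enyl)phenyl]-3-[4-(methoxymethoxy)phenyl]propan-1-one; 12 2-methylbut-3-yn-2-ol
Product: 13 1-[2,4-difluoro-5-(3-hydroxy-3-methylbut-1-ynyl)-3-(3-methylbut-2-enyl)phenyl]-3-[4-(methoxymethoxy)phenyl]propan-1-one
Conditions: PdCl2(PPh3)2 (3 mol %), CuI (5 mol %), Et3N/THF, 65 °C
Reagents that add atoms: none
Why: Sonogashira coupling of the electron-poor aryl bromide with the terminal alkyne should proceed readily, and triethylamine is too poor a nucleophile to displace the activated fluorines.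

Step 6
Reactants: 13 1-[2,4-difluoro-5-(3-hydroxy-3-methylbut-1-ynyl)-3-(3-methylbut-2-enyl)phenyl]-3-[4-(methoxymethoxy)phenyl]propan-1-one
Product: 14 1-[2,4-difluoro-5-[(Z)-3-hydroxy-3-methylbut-1-enyl]-3-(3-methylbut-2-enyl)phenyl]-3-[4-(methoxymethoxy)phenyl]propan-1-one
Conditions: H2 (1 atm), Pd/CaCO3 poisoned with Pb(OAc)2, quinoline, EtOAc, rt, stopped after one equivalent of H2
Reagents that add atoms: none
Why: Lindlar semi-hydrogenation delivers both hydrogens to the same face of the alkyne and so sets the Z alkene, while the trisubstituted prenyl alkene, the ketone and the C–F bonds should not be touched by the poisoned catalyst.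

Step 7
Reactants: 14 1-[2,4-difluoro-5-[(Z)-3-hydroxy-3-methylbut-1-enyl]-3-(3-methylbut-2-enyl)phenyl]-3-[4-(methoxymethoxy)phenyl]propan-1-one
Product: 15 1-[7-fluoro-2,2-dimethyl-8-(3-methylbut-2-enyl)-2H-chromen-6-yl]-3-[4-(methoxymethoxy)phenyl]propan-1-one
Conditions: Cs2CO3 (2 equiv), dry amine-free DMF, 60 °C
Reagents that add atoms: none
Why: Addition–elimination SNAr: carbonate generates the tertiary (Z)-allylic alkoxide in equilibrium, it adds to C8a to give a Meisenheimer anion whose charge is carried by the para C6 carbonyl oxygen, and loss of fluoride restores the arene with the new O1–C8a bond. The closest known reaction type is the intramolecular etherification of alkoxides on fluoroarenes activated by an ortho or para carbonyl group, as used for chromans and related benzo-fused ethers. The pyran closes in a 6-exo-trig sense, the oxygen attacking a ring sp2 carbon whose breaking π bond (C8a=C8) lies outside the new ring. No stereocentre is formed, and the Z alkene becomes the endocyclic C3=C4 bond. The step needs site selectivity between two activated fluorines, and geometry secures it: the Z alkene holds the alkoxide within bonding distance of C8a only, whereas the C7 fluorine is out of reach and has no intramolecular partner. The weak heterogeneous base keeps the concentration of the ketone enolate, which would switch off the activation, low, and enolisation is reversible while ring closure is not.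

Step 8
Reactants: 15 1-[7-fluoro-2,2-dimethyl-8-(3-methylbut-2-enyl)-2H-chromen-6-yl]-3-[4-(methoxymethoxy)phenyl]propan-1-one
Product: 17 1-[7-hydroxy-2,2-dimethyl-8-(3-methylbut-2-enyl)-2H-chromen-6-yl]-3-[4-(methoxymethoxy)phenyl]propan-1-one, via O-aryl acetohydroxamate 16 (not isolated)
Conditions: acetohydroxamic acid (3 equiv), K2CO3 (5 equiv), DMSO, 80–100 °C; aq NH4Cl work-up
Reagents that add atoms: acetohydroxamic acid, CC(=O)NO
Why: SNAr by the alpha-effect nucleophile acetohydroxamate at the fluorine ortho to the ketone, followed by base-induced Lossen-type fragmentation of the O-aryl hydroxamate, should release the phenoxide (hydroxide-surrogate hydroxylation), and the excess hydroxamic acid buffers the medium so that the ketone stays largely un-enolised.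

Step 9
Reactants: 17 1-[7-hydroxy-2,2-dimethyl-8-(3-methylbut-2-enyl)-2H-chromen-6-yl]-3-[4-(methoxymethoxy)phenyl]propan-1-one
Product: 18 1-[7-hydroxy-2,2-dimethyl-8-(3-methylbut-2-enyl)-2H-chromen-6-yl]-3-(4-hydroxyphenyl)propan-1-one
Conditions: 3 M aq HCl, MeOH, 40 °C
Reagents that add atoms: none
Why: Acid-catalysed acetal exchange with methanol cleaves the aryl methoxymethyl ether, and dilute acid at mild temperature is chosen so that the ortho-prenyl phenol should not cyclise and the chromene alkene should not add methanol.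

**Compound list**
1 | 3-(4-hydroxyphenyl)propanoic acid | O=C(O)CCc1ccc(O)cc1 | starting material
2 | 3-(4-hydroxyphenyl)-1-(1H-imidazol-1-yl)propan-1-one | O=C(CCc1ccc(O)cc1)n1ccnc1 | intermediate
3 | 3-(4-hydroxyphenyl)-N-methoxy-N-methylpropanamide | CON(C)C(=O)CCc1ccc(O)cc1 | intermediate
4 | N-methoxy-3-[4-(methoxymethoxy)phenyl]-N-methylpropanamide | CON(C)C(=O)CCc1ccc(OCOC)cc1 | intermediate
5 | 1-bromo-2,4-difluorobenzene | Fc1ccc(Br)c(F)c1 | starting material
6 | 1-bromo-3-methylbut-2-ene | CC(C)=CCBr | starting material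
7 | (3-bromo-2,6-difluorophenyl)lithium | [Li]c1c(F)ccc(Br)c1F | intermediate
8 | 1-bromo-2,4-difluoro-3-(3-methylbut-2-enyl)benzene | CC(C)=CCc1c(F)ccc(Br)c1F | intermediate
9 | [5-bromo-2,4-difluoro-3-(3-methylbut-2-enyl)phenyl]lithium | [Li]c1cc(Br)c(F)c(CC=C(C)C)c1F | intermediate
10 | lithium 1-[5-bromo-2,4-difluoro-3-(3-methylbut-2-enyl)phenyl]-1-[methoxy(methyl)amino]-3-[4-(methoxymethoxy)phenyl]propan-1-olate | [Li]OC(CCc1ccc(OCOC)cc1)(N(C)OC)c1cc(Br)c(F)c(CC=C(C)C)c1F | intermediate
11 | 1-[5-bromo-2,4-difluoro-3-(3-methylbut-2-enyl)phenyl]-3-[4-(methoxymethoxy)phenyl]propan-1-one | CC(C)=CCc1c(F)c(C(=O)CCc2ccc(OCOC)cc2)cc(Br)c1F | intermediate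
12 | 2-methylbut-3-yn-2-ol | CC(C)(O)C#C | starting material
13 | 1-[2,4-difluoro-5-(3-hydroxy-3-methylbut-1-ynyl)-3-(3-methylbut-2-enyl)phenyl]-3-[4-(methoxymethoxy)phenyl]propan-1-one | CC(C)=CCc1c(F)c(C(=O)CCc2ccc(OCOC)cc2)cc(C#CC(C)(C)O)c1F | intermediate
14 | 1-[2,4-difluoro-5-[(Z)-3-hydroxy-3-methylbut-1-enyl]-3-(3-methylbut-2-enyl)phenyl]-3-[4-(methoxymethoxy)phenyl]propan-1-one | CC(C)=CCc1c(F)c(C(=O)CCc2ccc(OCOC)cc2)cc(/C=C\C(C)(C)O)c1F | intermediate
15 | 1-[7-fluoro-2,2-dimethyl-8-(3-methylbut-2-enyl)-2H-chromen-6-yl]-3-[4-(methoxymethoxy)phenyl]propan-1-one | CC(C)=CCc1c(F)c(C(=O)CCc2ccc(OCOC)cc2)cc2c1OC(C)(C)C=C2 | intermediate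
16 | N-[[2,2-dimethyl-6-[3-[4-(methoxymethoxy)phenyl]propanoyl]-8-(3-methylbut-2-enyl)-2H-chromen-7-yl]oxy]acetamide | CC(C)=CCc1c(ONC(C)=O)c(C(=O)CCc2ccc(OCOC)cc2)cc2c1OC(C)(C)C=C2 | intermediate
17 | 1-[7-hydroxy-2,2-dimethyl-8-(3-methylbut-2-enyl)-2H-chromen-6-yl]-3-[4-(methoxymethoxy)phenyl]propan-1-one | CC(C)=CCc1c(O)c(C(=O)CCc2ccc(OCOC)cc2)cc2c1OC(C)(C)C=C2 | intermediate
18 | 1-[7-hydroxy-2,2-dimethyl-8-(3-methylbut-2-enyl)-2H-chromen-6-yl]-3-(4-hydroxyphenyl)propan-1-one | CC(C)=CCc1c(O)c(C(=O)CCc2ccc(O)cc2)cc2c1OC(C)(C)C=C2 | target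

**Step count**
Total step count: 9.
Longest linear sequence: 8 steps (steps 1, 2, 4, 5, 6, 7, 8 and 9); the arene branch (steps 3 to 9) is 7 steps.

**Steps most likely to fail**

Step 7. The ketone α-CH2 is more acidic than the tertiary alcohol, so enolisation may outrun alkoxide formation. The ring closure could then stall, or material could be lost through aldol-type self-condensation on prolonged heating. The fallback sets out from 14 and comes back at 15, and closes the pyran at O1–C2 instead of O1–C8a:
- Acetohydroxamic acid and K2CO3 in DMSO at 60–80 °C should displace the fluorine para to the ketone intermolecularly. That site is the expected one in DMSO, where no chelation favours the ortho position.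
- This gives N-[3-fluoro-6-[(Z)-3-hydroxy-3-methylbut-1-enyl]-4-[3-[4-(methoxymethoxy)phenyl]propanoyl]-2-(3-methylbut-2-enyl)phenoxy]acetamide F1, which fragments in the same flask to 1-[2-fluoro-4-hydroxy-5-[(Z)-3-hydroxy-3-methylbut-1-enyl]-3-(3-methylbut-2-enyl)phenyl]-3-[4-(methoxymethoxy)phenyl]propan-1-one F2.
- Catalytic pyridinium p-toluenesulfonate in CH2Cl2 at rt should then ionise the tertiary allylic alcohol and let the phenol oxygen close the ring (cyclodehydration of an ortho-hydroxycinnamyl carbinol), giving 15.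

Step 8. The C7 fluorine is crowded on both sides by the prenyl and acyl groups, and the ring is deactivated by electron donation from O1 into the ketone. Intermolecular attack may therefore be slow, and base-induced degradation may take over at the temperatures needed. The fallback sets out from 15 and comes back at 17, and delivers the oxygen intramolecularly:
- NH2OH·HCl and pyridine in EtOH at 70 °C give 1-[7-fluoro-2,2-dimethyl-8-(3-methylbut-2-enyl)-2H-chromen-6-yl]-3-[4-(methoxymethoxy)phenyl]propan-1-one oxime F3.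
- K2CO3 in DMF at 90 °C closes the pyrano-fused 3-{2-[4-(methoxymethoxy)phenyl]ethyl}-1,2-benzoxazole F4 by attack of the oximate oxygen on C7. The oxazole oxygen sits on the former C7 and the oxazole C3 on the former C6; the gem-dimethyl pyran and the prenyl group are unchanged.
- Mo(CO)6 in wet MeCN at 80 °C cleaves the N–O bond reductively to 6-[1-imino-3-[4-(methoxymethoxy)phenyl]propyl]-2,2-dimethyl-8-(3-methylbut-2-enyl)-2H-chromen-7-ol F5.
- Work-up with aqueous oxalic acid hydrolyses the imine to 17.

Step 4. Deprotonation may be incomplete or misdirected: removal of a benzylic–allylic proton of the prenyl CH2, bromine migration between aryllithium and aryl bromide, or loss of LiF to an aryne on warming. The aryllithium may also take an α-proton from the amide instead of adding. The fallback sets out from 5 and comes back at 11, and replaces deprotonation by halogen–magnesium exchange: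
- N-iodosuccinimide in CF3SO3H/CH2Cl2 iodinates 5 para to one fluorine and ortho to the other, giving 1-bromo-2,4-difluoro-5-iodobenzene F6.
- LiN(iPr)2 at −78 °C deprotonates between the fluorines to (3-bromo-2,6-difluoro-5-iodophenyl)lithium F7, which is prenylated with 6 under CuBr·SMe2 catalysis as in step 3 to 1-bromo-2,4-difluoro-5-iodo-3-(3-methylbut-2-enyl)benzene F8.
- iPrMgCl·LiCl in THF at −40 °C exchanges only the iodine, giving [5-bromo-2,4-difluoro-3-(3-methylbut-2-enyl)phenyl]magnesium chloride F9.
- F9 adds to Weinreb amide 4 to give chloromagnesium 1-[5-bromo-2,4-difluoro-3-(3-methylbut-2-enyl)phenyl]-1-[methoxy(methyl)amino]-3-[4-(methoxymethoxy)phenyl]propan-1-olate F10, and aqueous NH4Cl releases 11.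

**Further compounds**
F1 | step 7 | N-[3-fluoro-6-[(Z)-3-hydroxy-3-methylbut-1-enyl]-4-[3-[4-(methoxymethoxy)phenyl]propanoyl]-2-(3-methylbut-2-enyl)phenoxy]acetamide | CC(C)=CCc1c(F)c(C(=O)CCc2ccc(OCOC)cc2)cc(/C=C\C(C)(C)O)c1ONC(C)=O
F2 | step 7 | 1-[2-fluoro-4-hydroxy-5-[(Z)-3-hydroxy-3-methylbut-1-enyl]-3-(3-methylbut-2-enyl)phenyl]-3-[4-(methoxymethoxy)phenyl]propan-1-one | CC(C)=CCc1c(F)c(C(=O)CCc2ccc(OCOC)cc2)cc(/C=C\C(C)(C)O)c1O
F3 | step 8 | 1-[7-fluoro-2,2-dimethyl-8-(3-methylbut-2-enyl)-2H-chromen-6-yl]-3-[4-(methoxymethoxy)phenyl]propan-1-one oxime (mixture of oxime isomers) | CC(C)=CCc1c(F)c(C(=NO)CCc2ccc(OCOC)cc2)cc2c1OC(C)(C)C=C2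
F4 | step 8 | pyrano-fused 3-{2-[4-(methoxymethoxy)phenyl]ethyl}-1,2-benzoxazole (oxazole O on former C7, oxazole C3 on former C6, gem-dimethyl pyran and prenyl unchanged) | CC(C)=CCc1c2onc(CCc3ccc(OCOC)cc3)c2cc2C=CC(C)(C)Oc12
F5 | step 8 | 6-[1-imino-3-[4-(methoxymethoxy)phenyl]propyl]-2,2-dimethyl-8-(3-methylbut-2-enyl)-2H-chromen-7-ol | CC(C)=CCc1c(O)c(C(=N)CCc2ccc(OCOC)cc2)cc2c1OC(C)(C)C=C2
F6 | step 4 | 1-bromo-2,4-difluoro-5-iodobenzene | Fc1cc(F)c(I)cc1Br
F7 | step 4 | (3-bromo-2,6-difluoro-5-iodophenyl)lithium | [Li]c1c(F)c(I)cc(Br)c1F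
F8 | step 4 | 1-bromo-2,4-difluoro-5-iodo-3-(3-methylbut-2-enyl)benzene | CC(C)=CCc1c(F)c(I)cc(Br)c1F
F9 | step 4 | [5-bromo-2,4-difluoro-3-(3-methylbut-2-enyl)phenyl]magnesium chloride | Cl[Mg]c1cc(Br)c(F)c(CC=C(C)C)c1F
F10 | step 4 | chloromagnesium 1-[5-bromo-2,4-difluoro-3-(3-methylbut-2-enyl)phenyl]-1-[methoxy(methyl)amino]-3-[4-(methoxymethoxy)phenyl]propan-1-olate | Cl[Mg]OC(CCc1ccc(OCOC)cc1)(N(C)OC)c1cc(Br)c(F)c(CC=C(C)C)c1F
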